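**Retrosynthetic overview**

- Feature: in the 1,2-dioxolane (O1–O2–C3–C4–C5) both C3 (CH3, CH2CO2Me, C4) and C5 (CH3, CH2 of the 2-methyl-8-phenyloctyl chain, C4) are fully substituted and carry no hydrogen. Each C–O bond can therefore be fixed beforehand as a tertiary carbinol, and only O1–O2 remains to be made.
- Key disconnection: O1–O2, formed last by oxidative N–N coupling of a 1,3-bis(aminooxy) compound to a seven-membered cyclic hyponitrite, loss of N2 and collapse of the alkoxyl pair. This closes the dioxolane, the only ring built in the route.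
- The bis(aminooxy) compound comes from the di-tertiary 1,3-diol by double alkoxide amination. The CH2CO2Me arm is carried as CH2CH2OSi(iPr)3 and oxidised after ring closure.
- The diol comes from two rounds of terminal alkyne → Zr-catalysed methylalumination/formaldehyde → Sharpless epoxidation → Red-Al opening. Round one (L-(+)-tartrate) sets C5, round two (D-(−)-tartrate) sets C3.
- The first alkyne comes from (R)-citronellal, which supplies the side-chain methyl stereocentre, by cross-metathesis with 4-phenylbut-1-ene, hydrogenation and Ohira–Bestmann homologation.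

Key step: step 16

Remark on the chemistry: the arm is protected as a triisopropylsilyl ether because this group should not migrate to the neighbouring tertiary alkoxide during the amination. 3,3-Di-tert-butyloxaziridine is taken as a reagent prepared beforehand from the N–H ketimine and mCPBA. The sense of induction in steps 5 and 11 is assigned by analogy with geraniol, for which the L-(+)-tartrate gives the (2S,3S)-epoxide.

**Route**

Step 1
Reactants: 1 (R)-citronellal; 2 4-phenylbut-1-ene
Product: 3 (3R)-3-methyl-9-phenylnon-6-enal (E/Z mixture)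
Conditions: 2 (4 equiv), second-generation Hoveyda–Grubbs catalyst RuCl2(H2IMes)(=CH-C6H4-2-OiPr) (5 mol %), CH2Cl2, 40 °C
Reagents that add atoms: none
Why: Olefin cross-metathesis should exchange the isopropylidene end of the trisubstituted alkene for the 3-phenylpropylidene end of 2 with loss of 2-methylpropene, the aldehyde and the stereocentre taking no part, and the alkene geometry is of no consequence because the double bond is hydrogenated next.

Step 2
Reactants: 3 (3R)-3-methyl-9-phenylnon-6-enal
Product: 4 (3R)-3-methyl-9-phenylnonanal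
Conditions: H2 (1 atm), 10% Pd/C, EtOAc, rt
Reagents that add atoms: none
Why: Heterogeneous catalytic hydrogenation saturates the disubstituted alkene, while the aliphatic aldehyde and the benzene ring should survive at 1 atm in a non-alcoholic solvent.

Step 3
Reactants: 4 (3R)-3-methyl-9-phenylnonanal; 5 dimethyl (1-diazo-2-oxopropyl)phosphonate
Product: 6 (4R)-4-methyl-10-phenyldec-1-yne
Conditions: K2CO3, MeOH, 0 °C → rt
Reagents that add atoms: none
Why: Seyferth–Gilbert homologation in the Ohira–Bestmann variant turns the aldehyde into the terminal alkyne under mild base, and the stereocentre, which is β to the carbonyl, cannot epimerise.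

Step 4
Reactants: 6 (4R)-4-methyl-10-phenyldec-1-yne; 7 trimethylaluminium
Product: 9 (2E,5R)-3,5-dimethyl-11-phenylundec-2-en-1-ol, via E-alkenyldimethylalane 8 (not isolated)
Conditions: AlMe3 (2.5 equiv), Cp2ZrCl2 (0.25 equiv), CH2Cl2, 0 °C → rt; volatiles off; THF, (CH2O)n, 0 °C → rt; aq. KNaC4H4O6
Reagents that add atoms: formaldehyde (as paraformaldehyde), C=O
Why: Negishi zirconium-catalysed methylalumination adds CH3 and Al syn across the alkyne with CH3 on the internal carbon to give the E-alkenylalane 8, whose C–Al bond is hydroxymethylated by formaldehyde with retention to give the E-trisubstituted allylic alcohol.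

Step 5
Reactants: 9 (2E,5R)-3,5-dimethyl-11-phenylundec-2-en-1-ol
Product: 10 [(2S,3S)-3-methyl-3-[(2R)-2-methyl-8-phenyloctyl]oxiran-2-yl]methanol
Conditions: Ti(OiPr)4 (10 mol %), L-(+)-diisopropyl tartrate (12 mol %), t-BuOOH (2 equiv), 4 Å MS, CH2Cl2, −20 °C
Reagents that add atoms: tert-butyl hydroperoxide, CC(C)(C)OO
Why: Katsuki–Sharpless asymmetric epoxidation under reagent control: with the L-(+)-tartrate the E-trisubstituted allylic alcohol should be epoxidised on the face that gives the (2S,3S)-epoxide (the sense known for geraniol), which fixes the quaternary C–O centre that becomes ring C5, the remote methyl centre having no influence.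

Step 6
Reactants: 10 [(2S,3S)-3-methyl-3-[(2R)-2-methyl-8-phenyloctyl]oxiran-2-yl]methanol
Product: 11 (3S,5R)-3,5-dimethyl-11-phenylundecane-1,3-diol
Conditions: NaAlH2(OCH2CH2OMe)2, THF, 0 °C → rt; aq. KNaC4H4O6
Reagents that add atoms: none
Why: Red-Al opening of a 2,3-epoxy alcohol delivers hydride within the C1 alkoxyaluminate to C2, so the 1,3-diol forms and the tertiary C3–O bond, and with it the new stereocentre, is left untouched.

Step 7
Reactants: 11 (3S,5R)-3,5-dimethyl-11-phenylundecane-1,3-diol
Product: 12 (3S,5R)-3,5-dimethyl-11-phenyl-1,3-bis(triethylsilyloxy)undecane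
Conditions: Et3SiOTf (2.5 equiv), 2,6-lutidine, CH2Cl2, −78 → 0 °C
Reagents that add atoms: triethylsilyl trifluoromethanesulfonate, CC[Si](CC)(CC)OS(=O)(=O)C(F)(F)F
Why: Silylation with the silyl triflate and 2,6-lutidine is reactive enough to cap the tertiary hydroxyl as well as the primary one, so that the later β-oxygenated aldehyde cannot undergo retro-aldol cleavage or dehydration.

Step 8
Reactants: 12 (3S,5R)-3,5-dimethyl-11-phenyl-1,3-bis(triethylsilyloxy)undecane
Product: 13 (3S,5R)-3,5-dimethyl-11-phenyl-3-(triethylsilyloxy)undecanal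
Conditions: (COCl)2, DMSO, CH2Cl2, −78 → −30 °C; then Et3N, −78 °C → rt
Reagents that add atoms: none
Why: Direct Swern oxidation of a primary triethylsilyl ether: the activated sulfoxide reagent cleaves only the unhindered primary O–Si bond and oxidises that oxygen to the aldehyde, while the tertiary silyl ether is too hindered to react.

Step 9
Reactants: 13 (3S,5R)-3,5-dimethyl-11-phenyl-3-(triethylsilyloxy)undecanal; 5 dimethyl (1-diazo-2-oxopropyl)phosphonate
Product: 14 triethyl{[(4S,6R)-4,6-dimethyl-12-phenyldodec-1-yn-4-yl]oxy}silane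
Conditions: K2CO3, MeOH, 0 °C → rt
Reagents that add atoms: none
Why: Ohira–Bestmann (Seyferth–Gilbert) homologation of the aldehyde to the terminal alkyne, a reaction routinely run on β-silyloxy aldehydes without β-elimination.

Step 10
Reactants: 14 triethyl{[(4S,6R)-4,6-dimethyl-12-phenyldodec-1-yn-4-yl]oxy}silane; 7 trimethylaluminium
Product: 16 (2E,5S,7R)-3,5,7-trimethyl-13-phenyl-5-(triethylsilyloxy)tridec-2-en-1-ol, via E-alkenyldimethylalane 15 (not isolated)
Conditions: AlMe3 (2.5 equiv), Cp2ZrCl2 (0.25 equiv), CH2Cl2, 0 °C → rt; volatiles off; THF, (CH2O)n, 0 °C → rt; aq. KNaC4H4O6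
Reagents that add atoms: formaldehyde (as paraformaldehyde), C=O
Why: Negishi zirconium-catalysed methylalumination followed by formaldehyde, as in step 4, should again give only the E-allylic alcohol, silyl ethers being tolerated by AlMe3/Cp2ZrCl2 at room temperature.

Step 11
Reactants: 16 (2E,5S,7R)-3,5,7-trimethyl-13-phenyl-5-(triethylsilyloxy)tridec-2-en-1-ol
Product: 17 [(2R,3R)-3-[(2S,4R)-2,4-dimethyl-10-phenyl-2-(triethylsilyloxy)decyl]-3-methyloxiran-2-yl]methanol
Conditions: Ti(OiPr)4 (10 mol %), D-(−)-diisopropyl tartrate (12 mol %), t-BuOOH (2 equiv), 4 Å MS, CH2Cl2, −20 °C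
Reagents that add atoms: tert-butyl hydroperoxide, CC(C)(C)OO
Why: Katsuki–Sharpless asymmetric epoxidation under reagent control: the D-(−)-tartrate should deliver oxygen to the face opposite to that used in step 5 and give the (2R,3R)-epoxide, which fixes the quaternary C–O centre that becomes ring C3, the silyl ether keeping the tertiary oxygen away from titanium and from the epoxide.

Step 12
Reactants: 17 [(2R,3R)-3-[(2S,4R)-2,4-dimethyl-10-phenyl-2-(triethylsilyloxy)decyl]-3-methyloxiran-2-yl]methanol
Product: 18 (3S,5S,7R)-3,5,7-trimethyl-13-phenyl-5-(triethylsilyloxy)tridecane-1,3-diol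
Conditions: NaAlH2(OCH2CH2OMe)2, THF, 0 °C → rt; aq. KNaC4H4O6
Reagents that add atoms: none
Why: Red-Al opening of the 2,3-epoxy alcohol by internal hydride delivery to C2 gives the 1,3-diol with the new tertiary centre untouched (its descriptor changes from R to S only through the priority rules), and the silyl ether prevents a competing hydride delivery from the C5 oxygen.

Step 13
Reactants: 18 (3S,5S,7R)-3,5,7-trimethyl-13-phenyl-5-(triethylsilyloxy)tridecane-1,3-diol
Product: 19 (3S,5S,7R)-3,5,7-trimethyl-13-phenyltridecane-1,3,5-triol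
Conditions: Bu4NF, THF, rt
Reagents that add atoms: none
Why: Fluoride-induced cleavage of the tertiary triethylsilyl ether, driven by Si–F bond formation, frees the second tertiary hydroxyl without touching any stereocentre.

Step 14
Reactants: 19 (3S,5S,7R)-3,5,7-trimethyl-13-phenyltridecane-1,3,5-triol
Product: 20 (3S,5S,7R)-3,5,7-trimethyl-13-phenyl-1-(triisopropylsilyloxy)tridecane-3,5-diol
Conditions: iPr3SiCl (1.1 equiv), imidazole, DMF, 0 °C → rt
Reagents that add atoms: triisopropylsilyl chloride, CC(C)[Si](Cl)(C(C)C)C(C)C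
Why: Steric differentiation in silyl ether formation: iPr3SiCl with imidazole should silylate only the primary hydroxyl and leave both tertiary hydroxyls free.

Step 15
Reactants: 20 (3S,5S,7R)-3,5,7-trimethyl-13-phenyl-1-(triisopropylsilyloxy)tridecane-3,5-diol
Product: 22 (3S,5S,7R)-3,5-bis(aminooxy)-3,5,7-trimethyl-13-phenyl-1-(triisopropylsilyloxy)tridecane, via dipotassium dialkoxide 21 (not isolated)
Conditions: KH (2.5 equiv), DMPU, 0 °C → rt; then 3,3-di-tert-butyloxaziridine (3 equiv), −40 → 0 °C
Reagents that add atoms: 3,3-di-tert-butyloxaziridine, CC(C)(C)C1(NO1)C(C)(C)C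
Why: Electrophilic amination of alkoxides with an N–H oxaziridine: each tertiary potassium alkoxide attacks the ring nitrogen, the N–O bond of the reagent breaks and the ketone is expelled, so both O–NH2 groups are made on the existing oxygens with retention at C3 and C5.

Step 16
Reactants: 22 (3S,5S,7R)-3,5-bis(aminooxy)-3,5,7-trimethyl-13-phenyl-1-(triisopropylsilyloxy)tridecane
Product: 26 (3S,5S)-3,5-dimethyl-5-[(2R)-2-methyl-8-phenyloctyl]-3-[2-(triisopropylsilyloxy)ethyl]-1,2-dioxolane, via cyclic N,N'-dialkoxyhydrazine 23 (not isolated), via cyclic cis-hyponitrite 24 (not isolated), via 1,3-bis(alkoxyl) diradical 25 (not isolated)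
Conditions: PhI(OAc)2 (2.2 equiv), CH2Cl2 (0.005 M), −78 → −20 °C, dark
Reagents that add atoms: none
Why: Proposed new method: two equivalents of the trivalent iodine oxidant should take the two O–NH2 groups, held 1,3 on the carbon chain, through N–N coupling (an alkoxynitrene or N-iodane captured by the second nitrogen) to the cyclic N,N'-dialkoxyhydrazine 23 and on to the hyponitrite 24, whose N=N is forced cis by the seven-membered ring and should therefore lose N2 well below 0 °C, leaving the singlet pair of tertiary alkoxyl radicals 25 three atoms apart. The closest known reactions are the oxidation of O-alkylhydroxylamines to dialkyl hyponitrites through alkoxynitrenes and the in-cage recombination of alkoxyl radical pairs to dialkyl peroxides when dialkyl hyponitrites are thermolysed; neither has been used within one molecule to close a cyclic peroxide. The 1,2-dioxolane closes by radical–radical combination of O1 with O2, a net contraction of the seven-membered dioxadiazepine to the five-membered ring by extrusion of N2. No stereocentre is made and no C–O bond is broken, so C3 and C5 keep the configurations set in steps 11 and 5. The step needs N–N coupling within the molecule to beat coupling between molecules, which high dilution and slow warming should secure, and O–O collapse to beat β-scission of the tertiary alkoxyl radicals; the pair is born as a singlet at low temperature with the oxygens already 1,3, it is the same diradical through which 1,2-dioxolanes open reversibly on O–O homolysis, and the absence of hydrogen on C3 and C5 rules out disproportionation and oxime formation.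

Step 17
Reactants: 26 (3S,5S)-3,5-dimethyl-5-[(2R)-2-methyl-8-phenyloctyl]-3-[2-(triisopropylsilyloxy)ethyl]-1,2-dioxolane
Product: 27 2-[(3S,5S)-3,5-dimethyl-5-[(2R)-2-methyl-8-phenyloctyl]-1,2-dioxolan-3-yl]ethan-1-ol
Conditions: Bu4NF, THF, 0 °C → rt
Reagents that add atoms: none
Why: Fluoride desilylation; the peroxide carbons carry no hydrogen, so base-induced (Kornblum–DeLaMare type) cleavage of the O–O bond is not possible.

Step 18
Reactants: 27 2-[(3S,5S)-3,5-dimethyl-5-[(2R)-2-methyl-8-phenyloctyl]-1,2-dioxolan-3-yl]ethan-1-ol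
Product: 29 2-[(3R,5S)-3,5-dimethyl-5-[(2R)-2-methyl-8-phenyloctyl]-1,2-dioxolan-3-yl]acetic acid, via dioxolanylacetaldehyde 28 (not isolated)
Conditions: TEMPO (0.2 equiv), PhI(OAc)2 (2.2 equiv), MeCN/H2O (1:1), rt
Reagents that add atoms: water, O
Why: TEMPO/PhI(OAc)2 oxidation in aqueous acetonitrile takes the primary alcohol through the aldehyde 28 and its hydrate to the carboxylic acid under non-reducing, nearly neutral conditions that leave the O–O bond intact (C3 changes from S to R only through the priority rules).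

Step 19
Reactants: 29 2-[(3R,5S)-3,5-dimethyl-5-[(2R)-2-methyl-8-phenyloctyl]-1,2-dioxolan-3-yl]acetic acid
Product: 30 methyl 2-[(3R,5S)-3,5-dimethyl-5-[(2R)-2-methyl-8-phenyloctyl]-1,2-dioxolan-3-yl]acetate
Conditions: Me3SiCHN2, PhMe/MeOH (4:1), 0 °C
Reagents that add atoms: trimethylsilyldiazomethane, C[Si](C)(C)C=[N+]=[N-]
Why: Methyl ester formation with trimethylsilyldiazomethane in methanol is an O-alkylation of the acid under neutral conditions that avoids base-induced β-elimination of the peroxide from the ester.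

**Compound list**

1 | (R)-citronellal, (3R)-3,7-dimethyloct-6-enal | O=CC[C@H](C)CCC=C(C)C | starting material
2 | 4-phenylbut-1-ene | C=CCCc1ccccc1 | starting material
3 | (3R)-3-methyl-9-phenylnon-6-enal (6E drawn; E/Z mixture) | O=CC[C@H](C)CC/C=C/CCc1ccccc1 | intermediate
4 | (3R)-3-methyl-9-phenylnonanal | O=CC[C@H](C)CCCCCCc1ccccc1 | intermediate
5 | dimethyl (1-diazo-2-oxopropyl)phosphonate | CC(=O)C(=[N+]=[N-])P(=O)(OC)OC | starting material
6 | (4R)-4-methyl-10-phenyldec-1-yne | C#CC[C@H](C)CCCCCCc1ccccc1 | intermediate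
7 | trimethylaluminium | C[Al](C)C | starting material
8 | dimethyl[(1E,4R)-2,4-dimethyl-10-phenyldec-1-en-1-yl]alumane | C[Al](C)/C=C(\C)C[C@H](C)CCCCCCc1ccccc1 | intermediate
9 | (2E,5R)-3,5-dimethyl-11-phenylundec-2-en-1-ol | OC/C=C(\C)C[C@H](C)CCCCCCc1ccccc1 | intermediate
10 | [(2S,3S)-3-methyl-3-[(2R)-2-methyl-8-phenyloctyl]oxiran-2-yl]methanol | OC[C@H]1[C@](C)(C[C@H](C)CCCCCCc2ccccc2)O1 | intermediate
11 | (3S,5R)-3,5-dimethyl-11-phenylundecane-1,3-diol | OCC[C@](C)(C[C@H](C)CCCCCCc1ccccc1)O | intermediate
12 | (3S,5R)-3,5-dimethyl-11-phenyl-1,3-bis(triethylsilyloxy)undecane | CC[Si](CC)(CC)OCC[C@](C)(C[C@H](C)CCCCCCc1ccccc1)O[Si](CC)(CC)CC | intermediate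
13 | (3S,5R)-3,5-dimethyl-11-phenyl-3-(triethylsilyloxy)undecanal | O=CC[C@](C)(C[C@H](C)CCCCCCc1ccccc1)O[Si](CC)(CC)CC | intermediate
14 | triethyl{[(4S,6R)-4,6-dimethyl-12-phenyldodec-1-yn-4-yl]oxy}silane | C#CC[C@](C)(C[C@H](C)CCCCCCc1ccccc1)O[Si](CC)(CC)CC | intermediate
15 | dimethyl[(1E,4S,6R)-2,4,6-trimethyl-12-phenyl-4-(triethylsilyloxy)dodec-1-en-1-yl]alumane | C[Al](C)/C=C(\C)C[C@](C)(C[C@H](C)CCCCCCc1ccccc1)O[Si](CC)(CC)CC | intermediate
16 | (2E,5S,7R)-3,5,7-trimethyl-13-phenyl-5-(triethylsilyloxy)tridec-2-en-1-ol | OC/C=C(\C)C[C@](C)(C[C@H](C)CCCCCCc1ccccc1)O[Si](CC)(CC)CC | intermediate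
17 | [(2R,3R)-3-[(2S,4R)-2,4-dimethyl-10-phenyl-2-(triethylsilyloxy)decyl]-3-methyloxiran-2-yl]methanol | OC[C@@H]1[C@@](C)(C[C@](C)(C[C@H](C)CCCCCCc2ccccc2)O[Si](CC)(CC)CC)O1 | intermediate
18 | (3S,5S,7R)-3,5,7-trimethyl-13-phenyl-5-(triethylsilyloxy)tridecane-1,3-diol | OCC[C@@](O)(C)C[C@](C)(C[C@H](C)CCCCCCc1ccccc1)O[Si](CC)(CC)CC | intermediate
19 | (3S,5S,7R)-3,5,7-trimethyl-13-phenyltridecane-1,3,5-triol | OCC[C@@](O)(C)C[C@](C)(C[C@H](C)CCCCCCc1ccccc1)O | intermediate
20 | (3S,5S,7R)-3,5,7-trimethyl-13-phenyl-1-(triisopropylsilyloxy)tridecane-3,5-diol | CC(C)[Si](C(C)C)(C(C)C)OCC[C@@](O)(C)C[C@](C)(C[C@H](C)CCCCCCc1ccccc1)O | intermediate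
21 | dipotassium 3,5-dialkoxide of 20 | CC(C)[Si](C(C)C)(C(C)C)OCC[C@@]([O-])(C)C[C@](C)(C[C@H](C)CCCCCCc1ccccc1)[O-].[K+].[K+] | intermediate
22 | (3S,5S,7R)-3,5-bis(aminooxy)-3,5,7-trimethyl-13-phenyl-1-(triisopropylsilyloxy)tridecane | CC(C)[Si](C(C)C)(C(C)C)OCC[C@@](ON)(C)C[C@](C)(C[C@H](C)CCCCCCc1ccccc1)ON | intermediate
23 | cyclic N,N'-dialkoxyhydrazine: 1,4,2,3-dioxadiazepane in which O1–N2H–N3H–O4 bridges the two quaternary carbons of 22, configurations unchanged | CC(C)[Si](C(C)C)(C(C)C)OCC[C@@]1(C)C[C@](C)(C[C@H](C)CCCCCCc2ccccc2)ONNO1 | intermediate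
24 | cyclic cis-hyponitrite: the 6,7-dihydro-5H-1,4,2,3-dioxadiazepine formed from 23 by loss of two hydrogens (N=N), configurations unchanged | CC(C)[Si](C(C)C)(C(C)C)OCC[C@@]1(C)C[C@](C)(C[C@H](C)CCCCCCc2ccccc2)ON=NO1 | intermediate
25 | 1,3-bis(alkoxyl) diradical left after loss of N2 from 24, oxygen radicals on the two quaternary carbons | CC(C)[Si](C(C)C)(C(C)C)OCC[C@@]([O])(C)C[C@](C)(C[C@H](C)CCCCCCc1ccccc1)[O] | intermediate
26 | (3S,5S)-3,5-dimethyl-5-[(2R)-2-methyl-8-phenyloctyl]-3-[2-(triisopropylsilyloxy)ethyl]-1,2-dioxolane | CC(C)[Si](C(C)C)(C(C)C)OCC[C@@]1(C)C[C@](C)(C[C@H](C)CCCCCCc2ccccc2)OO1 | intermediate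
27 | 2-[(3S,5S)-3,5-dimethyl-5-[(2R)-2-methyl-8-phenyloctyl]-1,2-dioxolan-3-yl]ethan-1-ol | OCC[C@@]1(C)C[C@](C)(C[C@H](C)CCCCCCc2ccccc2)OO1 | intermediate
28 | 2-[(3R,5S)-3,5-dimethyl-5-[(2R)-2-methyl-8-phenyloctyl]-1,2-dioxolan-3-yl]acetaldehyde | O=CC[C@@]1(C)C[C@](C)(C[C@H](C)CCCCCCc2ccccc2)OO1 | intermediate
29 | 2-[(3R,5S)-3,5-dimethyl-5-[(2R)-2-methyl-8-phenyloctyl]-1,2-dioxolan-3-yl]acetic acid | OC(=O)C[C@@]1(C)C[C@](C)(C[C@H](C)CCCCCCc2ccccc2)OO1 | intermediate
30 | methyl 2-[(3R,5S)-3,5-dimethyl-5-[(2R)-2-methyl-8-phenyloctyl]-1,2-dioxolan-3-yl]acetate | COC(=O)C[C@@]1(C)C[C@](C)(C[C@H](C)CCCCCCc2ccccc2)OO1 | target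

**Step count and risks**

Total step count: 19. Longest linear sequence: 19 steps (from 1 to 30).

Steps most likely to fail:

1. Step 16 (new method). The oxidised aminooxy groups may couple between molecules instead of within one, the alkoxynitrene may fragment before the second nitrogen captures it, or the nascent alkoxyl pair may undergo β-scission faster than it closes the O–O bond. The fallback uses the known oxetane/hydrogen peroxide route to 1,2-dioxolane-3-acetates; it sets out from 9 and comes back at 30.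
   - Allylic alcohol 9 would be epoxidised with the enantiomeric catalyst (Ti(OiPr)4, D-(−)-diisopropyl tartrate, t-BuOOH) to the (2R,3R)-epoxy alcohol F1 and opened with Red-Al to the (3R,5R)-diol F2. The tertiary centre is deliberately the epimer of that in 11, because it is inverted later.
   - TEMPO/PhI(OAc)2 oxidation would give the hydroxy aldehyde F3, and MeMgBr (2.2 equiv, −78 °C) the secondary/tertiary diol F4 as a mixture of carbinol epimers.
   - Selective mesylation of the secondary hydroxyl would give the mesylate F5, and KOtBu would close the oxetane F6 by Williamson displacement.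
   - Me3SiOTf-catalysed opening with ethereal H2O2 takes place at the tertiary carbon with inversion and should give the hydroperoxy alcohol F7, which now has the C5 configuration of the target.
   - Protection of the hydroperoxide with 2-methoxypropene/PPTS would give the peroxyketal F8, and Dess–Martin oxidation the ketone F9. Acidic methanol would unmask the hydroperoxide, which closes on the ketone and is ketalised to the 3-methoxy-1,2-dioxolane F10.
   - TiCl4 with 1-methoxy-1-(trimethylsilyloxy)ethene would add the acetate arm through the dioxolan-3-yl cation and give 30 together with its C3 epimer. Here C3 is under substrate control only, so the epimer would have to be removed by chromatography.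

2. Step 15. The second amination may stall on the hindered, aggregated dialkoxide, or the silyl group may migrate to a tertiary alkoxide. The fallback aminates each tertiary oxygen separately as a mono-alkoxide, using the silyl ether already present; it sets out from 18 and comes back at 22.
   - Diol 18 would be silylated on the primary hydroxyl (iPr3SiCl, imidazole) to the mono-alcohol F11.
   - Amination of the C3 potassium alkoxide (KH, DMPU; 3,3-di-tert-butyloxaziridine) would give the mono(aminooxy) compound F12.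
   - Selective cleavage of the tertiary triethylsilyl ether with HF·pyridine in THF/pyridine would give the aminooxy alcohol F13.
   - A second alkoxide amination at C5 would give 22.

3. Step 10. Carbometalation may be slow or poorly regioselective next to the quaternary silyloxy centre, and the Lewis-acidic medium may strip the triethylsilyl ether. The fallback builds the trisubstituted alkene by olefination; it sets out from 14 and comes back at 16.
   - Gold-catalysed hydration of alkyne 14 (Ph3PAuNTf2, aqueous 1,4-dioxane) would give the methyl ketone F14.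
   - Horner–Wadsworth–Emmons olefination with triethyl phosphonoacetate/NaH should favour the E-enoate F15, the Z isomer being removed by chromatography.
   - Reduction with i-Bu2AlH in CH2Cl2 at −78 °C would give 16.

Further compounds
F1 | step 16 | [(2R,3R)-3-methyl-3-[(2R)-2-methyl-8-phenyloctyl]oxiran-2-yl]methanol | OC[C@@H]1[C@@](C)(C[C@H](C)CCCCCCc2ccccc2)O1
F2 | step 16 | (3R,5R)-3,5-dimethyl-11-phenylundecane-1,3-diol | OCC[C@@](C)(C[C@H](C)CCCCCCc1ccccc1)O
F3 | step 16 | (3R,5R)-3-hydroxy-3,5-dimethyl-11-phenylundecanal | O=CC[C@@](C)(C[C@H](C)CCCCCCc1ccccc1)O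
F4 | step 16 | (4R,6R)-4,6-dimethyl-12-phenyldodecane-2,4-diol (both C2 epimers) | CC(O)C[C@@](C)(C[C@H](C)CCCCCCc1ccccc1)O
F5 | step 16 | (4R,6R)-4-hydroxy-4,6-dimethyl-12-phenyldodecan-2-yl methanesulfonate (both C2 epimers) | CC(OS(C)(=O)=O)C[C@@](C)(C[C@H](C)CCCCCCc1ccccc1)O
F6 | step 16 | (2R)-2,4-dimethyl-2-[(2R)-2-methyl-8-phenyloctyl]oxetane (both C4 epimers) | CC1C[C@@](C)(C[C@H](C)CCCCCCc2ccccc2)O1
F7 | step 16 | (4S,6R)-4-hydroperoxy-4,6-dimethyl-12-phenyldodecan-2-ol (both C2 epimers) | CC(O)C[C@](C)(C[C@H](C)CCCCCCc1ccccc1)OO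
F8 | step 16 | (4S,6R)-4-[(2-methoxypropan-2-yl)peroxy]-4,6-dimethyl-12-phenyldodecan-2-ol (both C2 epimers) | CC(O)C[C@](C)(C[C@H](C)CCCCCCc1ccccc1)OOC(C)(C)OC
F9 | step 16 | (4S,6R)-4-[(2-methoxypropan-2-yl)peroxy]-4,6-dimethyl-12-phenyldodecan-2-one | CC(=O)C[C@](C)(C[C@H](C)CCCCCCc1ccccc1)OOC(C)(C)OC
F10 | step 16 | (5S)-3-methoxy-3,5-dimethyl-5-[(2R)-2-methyl-8-phenyloctyl]-1,2-dioxolane (both C3 epimers) | COC1(C)C[C@](C)(C[C@H](C)CCCCCCc2ccccc2)OO1
F11 | step 15 | (3S,5S,7R)-3,5,7-trimethyl-13-phenyl-5-(triethylsilyloxy)-1-(triisopropylsilyloxy)tridecan-3-ol | CC(C)[Si](C(C)C)(C(C)C)OCC[C@@](O)(C)C[C@](C)(C[C@H](C)CCCCCCc1ccccc1)O[Si](CC)(CC)CC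
F12 | step 15 | (3S,5S,7R)-3-(aminooxy)-3,5,7-trimethyl-13-phenyl-5-(triethylsilyloxy)-1-(triisopropylsilyloxy)tridecane | CC(C)[Si](C(C)C)(C(C)C)OCC[C@@](ON)(C)C[C@](C)(C[C@H](C)CCCCCCc1ccccc1)O[Si](CC)(CC)CC
F13 | step 15 | (3S,5S,7R)-3-(aminooxy)-3,5,7-trimethyl-13-phenyl-1-(triisopropylsilyloxy)tridecan-5-ol | CC(C)[Si](C(C)C)(C(C)C)OCC[C@@](ON)(C)C[C@](C)(C[C@H](C)CCCCCCc1ccccc1)O
F14 | step 10 | (4S,6R)-4,6-dimethyl-12-phenyl-4-(triethylsilyloxy)dodecan-2-one | CC(=O)C[C@](C)(C[C@H](C)CCCCCCc1ccccc1)O[Si](CC)(CC)CC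
F15 | step 10 | ethyl (2E,5S,7R)-3,5,7-trimethyl-13-phenyl-5-(triethylsilyloxy)tridec-2-enoate | CCOC(=O)/C=C(\C)C[C@](C)(C[C@H](C)CCCCCCc1ccccc1)O[Si](CC)(CC)CC
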